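**Plan**

1. Quinone numbering: C1(=O), C2(OH), C3(octadecyl), C4(=O), C5(OMe), C6(H). The six-membered ring consists of two O=C–C=C–O triads (C4–C3–C2 and C1–C6–C5) joined head to tail. Each oxygen-bearing sp2 carbon (C2, C5) can be held as a carbonyl-chelated vinyl anion, and each carbonyl carbon (C1, C4) can act as an acyl electrophile.
2. Retrosynthesis: the C2 hydroxyl goes back to a methyl ether (12). Then C4–C5 and C1–C2 are cut together, giving methyl (E)-3-methoxyacrylate 1 and its 2-octadecyl acid chloride 8. Last, the bond from C3 to the chain is cut (vinyl bromide 3 plus an octadecylzinc reagent).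
3. Forward: the chain is joined to one three-carbon unit first (steps 1–4). The only ring is then closed in one flask by lithiation, acylation, second lithiation and ring-closing acylation (step 5). Selective hydrolysis of the C2 methyl ether ends the route.
4. Stereochemistry: the target has no stereocentre. The (E) geometry of one acrylate unit comes from commercial 1, and that of the other is kept in the cross-coupling; it places H, then Li, cis to the carbonyl, which is what lets the ring close.

Key step: step 5

Remark on the chemistry: lithium 2,2,6,6-tetramethylpiperidide (LiTMP) is taken as the purchased base, and dibromide 2 forms as a mixture of diastereomers that converge on 3.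

**Step 1**
Reactants: 1 methyl (E)-3-methoxyacrylate
Product: 3 methyl (Z)-2-bromo-3-methoxyacrylate, via methyl 2,3-dibromo-3-methoxypropanoate 2 (not isolated)
Conditions: Br2 (1.0 equiv), CH2Cl2, 0 °C; then Et3N (1.3 equiv), 0 °C to rt
Reagents that add atoms: bromine, BrBr
Why: Bromine adds across the electron-rich enol-ether double bond and triethylamine then removes the acidic C2 hydrogen with loss of the labile C3 bromide (bromination–dehydrobromination), which should leave the more stable isomer with OMe trans to the ester.

**Step 2**
Reactants: 4 1-bromooctadecane; 3 methyl (Z)-2-bromo-3-methoxyacrylate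
Product: 6 methyl (E)-3-methoxy-2-octadecylacrylate, via octadecylzinc bromide 5 (not isolated)
Conditions: Zn dust (1.5 equiv), I2 (5 mol %), DMA, 80 °C; then 3, PdCl2(dppf) (3 mol %), DMA/THF, 50 °C
Reagents that add atoms: none
Why: Zinc insertion into the primary C–Br bond followed by a Negishi sp3–sp2 cross-coupling, which replaces the vinyl bromide with retention of the alkene geometry, so OMe stays trans to the ester (now designated E), while the dppf ligand should suppress β-hydride elimination.

**Step 3**
Reactants: 6 methyl (E)-3-methoxy-2-octadecylacrylate
Product: 7 (E)-3-methoxy-2-octadecylacrylic acid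
Conditions: LiOH·H2O (3 equiv), THF/MeOH/H2O, 50 °C; then 1 M HCl to pH 3, 0 °C
Reagents that add atoms: lithium hydroxide, [Li+].[OH-]
Why: Saponification of the methyl ester by acyl substitution; the β-methoxy enol ether is a vinylogous carbonate that should resist hydroxide at this temperature and should survive the brief, cold acidification.

**Step 4**
Reactants: 7 (E)-3-methoxy-2-octadecylacrylic acid
Product: 8 (E)-3-methoxy-2-octadecylacryloyl chloride
Conditions: (COCl)2 (1.3 equiv), DMF (cat.), CH2Cl2, 0 °C to rt; evaporate, use crude
Reagents that add atoms: oxalyl chloride, O=C(Cl)C(Cl)=O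
Why: Vilsmeier-type activation of the acid with oxalyl chloride and DMF gives the acid chloride under conditions that β-methoxyacryloyl chlorides tolerate, and the alkene geometry is not touched.

**Step 5**
Reactants: 1 methyl (E)-3-methoxyacrylate; 8 (E)-3-methoxy-2-octadecylacryloyl chloride
Product: 12 2,5-dimethoxy-3-octadecyl-1,4-benzoquinone, via methyl (E)-3-lithio-3-methoxyacrylate 9 (not isolated), via methyl (2E,5E)-3,6-dimethoxy-5-octadecyl-4-oxohexa-2,5-dienoate 10 (not isolated), via methyl (2E,5E)-6-lithio-3,6-dimethoxy-5-octadecyl-4-oxohexa-2,5-dienoate 11 (not isolated)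
Conditions: 1 (1.05 equiv), LiTMP (1.05 equiv), THF, −100 °C; inverse addition to 8 in THF, −100 °C; then LiTMP (1.1 equiv), −100 to −60 °C; AcOH quench, −78 °C
Reagents that add atoms: none
Why: Proposed new method: deprotonation of 1 at its oxygen-bearing vinyl carbon, cis to the ester carbonyl, gives the chelate-stabilised vinyllithium 9, which is acylated by acid chloride 8 to give dienone 10 (bond C4–C5); a second equivalent of LiTMP then removes the vinyl hydrogen at the future C2, which lies cis to the new ketone, and vinyllithium 11 attacks the methyl ester with loss of methoxide (bond C1–C2), so that two β-methoxyacryloyl units are joined head to tail in an anionic [3+3] sense. The closest known reaction types are the carbonyl-directed β-lithiation of β-alkoxyacrylates with trapping by carbonyl electrophiles, the acylation of vinyllithiums by acid chlorides and the Dieckmann-type ring closure. The six-membered ring closes in the 6-exo-trig mode, and this needs the two ring bonds cis on each double bond, which the (E) geometry of 1 and 8 supplies because it places H, and hence Li, cis to the carbonyl in both halves. No stereocentre is formed. The step needs cross-coupling over self-condensation and vinylic over allylic deprotonation: the first is secured by giving the nucleophilic role to 1 alone and the electrophilic role (acid chloride, inverse addition at −100 °C) to 8 alone, and the second by the order of bond formation, which leaves the first CH2 of the octadecyl chain in 10 on the α-carbon of the enone, where it is cross-conjugated and not acidified.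

**Step 6**
Reactants: 12 2,5-dimethoxy-3-octadecyl-1,4-benzoquinone
Product: 13 irisoquin (2-hydroxy-5-methoxy-3-octadecyl-1,4-benzoquinone)
Conditions: 70% aq HClO4, 1,4-dioxane, rt
Reagents that add atoms: water, O
Why: Acid-catalysed addition–elimination hydrolysis of a vinylogous methyl ester; the C2 methoxy group is flanked by the C3 octadecyl chain and twisted out of conjugation, so it should be cleaved first (the known behaviour of 3-alkyl-2,5-dimethoxy-1,4-benzoquinones), and the resulting hydroxyquinone is deactivated toward a second hydrolysis.

**Compound list**

1 | methyl (E)-3-methoxyacrylate | CO/C=C/C(=O)OC | starting material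
2 | methyl 2,3-dibromo-3-methoxypropanoate (mixture of racemic diastereomers) | COC(Br)C(Br)C(=O)OC | intermediate
3 | methyl (Z)-2-bromo-3-methoxyacrylate | CO/C=C(Br)/C(=O)OC | intermediate
4 | 1-bromooctadecane | CCCCCCCCCCCCCCCCCCBr | starting material
5 | octadecylzinc bromide | CCCCCCCCCCCCCCCCCC[Zn]Br | intermediate
6 | methyl (E)-3-methoxy-2-octadecylacrylate | CO/C=C(CCCCCCCCCCCCCCCCCC)/C(=O)OC | intermediate
7 | (E)-3-methoxy-2-octadecylacrylic acid | CO/C=C(CCCCCCCCCCCCCCCCCC)/C(=O)O | intermediate
8 | (E)-3-methoxy-2-octadecylacryloyl chloride | CO/C=C(CCCCCCCCCCCCCCCCCC)/C(=O)Cl | intermediate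
9 | methyl (E)-3-lithio-3-methoxyacrylate (lithium cis to the ester) | CO/C([Li])=C/C(=O)OC | intermediate
10 | methyl (2E,5E)-3,6-dimethoxy-5-octadecyl-4-oxohexa-2,5-dienoate | CO/C=C(CCCCCCCCCCCCCCCCCC)/C(=O)/C(OC)=C\C(=O)OC | intermediate
11 | methyl (2E,5E)-6-lithio-3,6-dimethoxy-5-octadecyl-4-oxohexa-2,5-dienoate | CO/C([Li])=C(CCCCCCCCCCCCCCCCCC)/C(=O)/C(OC)=C\C(=O)OC | intermediate
12 | 2,5-dimethoxy-3-octadecyl-1,4-benzoquinone | COC1=CC(=O)C(OC)=C(CCCCCCCCCCCCCCCCCC)C1=O | intermediate
13 | irisoquin (2-hydroxy-5-methoxy-3-octadecyl-1,4-benzoquinone) | CCCCCCCCCCCCCCCCCCC1=C(O)C(=O)C=C(OC)C1=O | target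

**Count**

Total steps: 6. Longest linear sequence: 6 steps (1 → 3 → 6 → 7 → 8 → 12 → 13).

**Steps most likely to fail**

Step 5 (Proposed new method). The vinyllithium 9 may add a second time to the ketone of 10, or may self-condense before it is acylated. In the second stage the amide base may add in a conjugate sense instead of deprotonating the vinyl position. The fallback uses known chemistry, sets out from 4 and comes back at 12. Commercial 1,2,4,5-tetramethoxybenzene would be lithiated between two methoxy groups (n-BuLi, TMEDA, THF, 0 °C) and alkylated with 4 to give 1,2,4,5-tetramethoxy-3-octadecylbenzene F1. Oxidative demethylation of F1 with (NH4)2Ce(NO3)6 in MeCN/H2O at 0 °C should then give 12. The ring is thus taken from an arene and not built.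

Step 6. Hydrolysis may not stop after one ether, or may take place at the C5 methoxy group. The fallback sets out from 12 and comes back at 13. Both ethers would be hydrolysed (aq NaOH, dioxane, reflux; then HCl) to 2,5-dihydroxy-3-octadecyl-1,4-benzoquinone F2. F2 would then be mono-etherified under equilibrium control (MeOH, BF3·OEt2, rt), where the unhindered C5 hydroxyl should be methylated in preference to the C2 hydroxyl next to the chain.

Step 2. Zinc insertion into the long-chain bromide may be incomplete, the alkylzinc may be protonated, or the alkylpalladium intermediate may undergo β-hydride elimination before the slow coupling at the hindered α-position. The fallback sets out from 4 and comes back at 6. The lithium enolate of commercial methyl 3,3-dimethoxypropanoate (lithium diisopropylamide, THF/DMPU, −78 to 0 °C) would be alkylated with 4 to give methyl 2-(dimethoxymethyl)icosanoate F3. Acid-catalysed loss of methanol from F3 (TsOH cat., toluene, reflux with removal of MeOH) should then give 6 as the more stable (E) isomer. The chain is thus attached by enolate alkylation and not by cross-coupling.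

**Further compounds**

F1 | step 5 | 1,2,4,5-tetramethoxy-3-octadecylbenzene | COc1cc(OC)c(OC)c(CCCCCCCCCCCCCCCCCC)c1OC
F2 | step 6 | 2,5-dihydroxy-3-octadecyl-1,4-benzoquinone | CCCCCCCCCCCCCCCCCCC1=C(O)C(=O)C=C(O)C1=O
F3 | step 2 | methyl 2-(dimethoxymethyl)icosanoate (racemic) | CCCCCCCCCCCCCCCCCCC(C(OC)OC)C(=O)OC
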